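I started with the easy step of laying Saturday's and Friday's percent curves over each other. Their charges of starting material differ 1.57-fold at equal catalyst, yet the readings match within scatter, so I expected the new flask, with 2.0 mM and the same 0.16 mM of catalyst, to follow their mean.

| flask | starting material | catalyst | remark | time |
|---|---|---|---|---|
| Saturday's | 2.8 mM | 0.16 mM | run made earlier |  |
| Friday's | 4.4 mM | 0.16 mM | run made earlier |  |
| Wednesday's | 2 mM | 0.080 mM | run made earlier |  |
| flask | 2.0 mM | 0.16 mM |  | 10 min |

| run | time / min | target / % |
|---|---|---|
| Saturday's | 0.667 | 34.3 |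
| Saturday's | 1.00 | 44.9 |
| Saturday's | 1.50 | 53.8 |
| Saturday's | 2.50 | 60.5 |
| Saturday's | 4.00 | 59.1 |
| Saturday's | 6.00 | 51.0 |
| Friday's | 0.667 | 36.7 |
| Friday's | 1.00 | 47.1 |
| Friday's | 1.50 | 54.0 |
| Friday's | 2.50 | 61.5 |
| Friday's | 4.00 | 59.2 |
| Friday's | 6.00 | 52.4 |
| Wednesday's | 0.667 | 19.5 |
| Wednesday's | 1.33 | 33.8 |
| Wednesday's | 2.00 | 41.2 |
| Wednesday's | 4.00 | 50.4 |
| Wednesday's | 6.00 | 48.9 |

(readings scatter by 1 percentage point)

- when, up to 10 min, the flask holds most target
- the amount of target, in percent of the starting material charged, at that time

- reactions considered so far: starting material + catalyst -> catalyst + target; starting material -> side product; catalyst + target -> catalyst + over-reaction product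

I read the tail first. Between 4.00 min and 6.00 min the mean target fell at 0.0673 min⁻¹. I took this as the tail rate, the pseudo-first-order loss of target at a given catalyst charge once feeding has stopped. Since catalyst is a reactant of that step, the rate scales with the catalyst charge.

Drawn back to zero time, the tail starts at 77.4%, and the target curve is that tail minus a gap which starts equal to it. At 1.50 min the gap was 16 percentage points, so it closes at 1.05 min⁻¹, 15.6 times faster than the tail falls. In my reckoning the flask's curve therefore starts with a slope, the gap's less the tail's, of 0.761 min⁻¹ as a fraction of the charge and bends near 0.952 min. It crests where the closing gap's slope crosses the tail's, at the logarithm of the rate ratio over the rate difference: 2.80 min, with 60.0% target.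

The forecast gave 2.8 min (2.3 min to 3.2 min) and 60.5% (57% to 63%), reasoning that “Loss of starting material therefore looks first order”. My peak stood slightly lower.

The simulation gave 2.77 min and 61.3%.

    starting material + catalyst → catalyst + target (k = 81.2 M⁻¹ s⁻¹)
    starting material → side product (k = 0.00450 s⁻¹)
    catalyst + target → catalyst + over-reaction product (k = 7.21 M⁻¹ s⁻¹)

Beyond the crest, the tail rate carries my curve to 39.5% at 10 min, and the flask held 39.8% target. A neighbour charged with 0.64 mM of catalyst has 4.00 times the catalyst, so its tail rate is 0.269 min⁻¹. Of its charge, 92.0% did not become side product, and that share decayed over 10 min leaves 6.23%. The neighbour ended with 6.29% target.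

All runs come from a simulation on assumed constants.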